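The synthesis rests on cutting the C2–C1′ bond between the pyranone ring C and the 2,3-dimethoxyphenyl ring B. The key step is a Pd(II)-catalysed aerobic oxidative boron-Heck arylation. It joins unprotected 5,7-dihydroxychromone and 2,3-dimethoxyphenylboronic acid directly at C2–H. It exploits the polarised vinylogous ester O1–C2=C3–C4=O of ring C, whose β-carbon C2 takes the aryl group from palladium. The precursor therefore carries no halogen, metal or protecting group, and the flavone core is complete after one operation. Ring A is then finished at its two analogous, oxygen-flanked positions C6 and C8 by dibromination and copper-catalysed bromide-to-methoxide exchange.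

Key step: step 1

Remark: the target has no stereocentre and the C2–C1′ axis rotates freely, so only one stereoisomer exists; 5,7-dihydroxychromone (1) is taken as a catalogue compound.

Step 1
Reactants: 1 5,7-dihydroxy-4H-chromen-4-one; 2 (2,3-dimethoxyphenyl)boronic acid
Product: 3 5,7-dihydroxy-2-(2,3-dimethoxyphenyl)-4H-chromen-4-one
Conditions: 2 (2.5 equiv, in portions), Pd(TFA)2 (10 mol %), 5-nitro-1,10-phenanthroline (20 mol %), O2 (1 atm), DMSO, 100 °C
Reagents that add atoms: none
Why: This is an oxidative boron-Heck reaction, a known way to arylate chromones at C2–H with arylboronic acids: transmetalation gives a phenanthroline-bound Pd(II)–aryl species that inserts syn into C2=C3, placing the aryl group on the electrophilic β-carbon C2 and palladium on C3 as a palladium enolate. C-/O-enolate tautomerisation brings palladium syn to H-2, β-hydride elimination releases the flavone, and O2 returns the reduced palladium to Pd(II). No ring is closed and no stereocentre is formed. The step needs C2 over C3 selectivity, which the polarity of O1–C2=C3–C4=O secures and the 5-OH···O=C4 hydrogen bond reinforces. It also needs Heck termination over protonolysis, which dry DMSO under O2 favours, and material diverted to conjugate addition should be dehydrogenated to the same flavone by the same catalyst. The chelating nitrogen ligand should suppress electrophilic palladation at C6/C8 and compete with the 5-OH/C4=O chelate for palladium, the resorcinol-type phenols should resist O2 in a neutral medium, and excess 2 covers protodeboronation and homocoupling of the ortho-methoxy boronic acid.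

Step 2
Reactants: 3 5,7-dihydroxy-2-(2,3-dimethoxyphenyl)-4H-chromen-4-one
Product: 4 6,8-dibromo-5,7-dihydroxy-2-(2,3-dimethoxyphenyl)-4H-chromen-4-one
Conditions: NBS (2.05 equiv), DMF, 0 °C to rt, dark
Reagents that add atoms: N-bromosuccinimide, O=C1CCC(=O)N1Br
Why: In this electrophilic aromatic bromination, C6 and C8 each lie ortho or para to three oxygen donors (5-OH, 7-OH, O1) and are far more nucleophilic than C3 or ring B, which the chromone C2 deactivates, so two equivalents of NBS should stop at the 6,8-dibromide.

Step 3
Reactants: 4 6,8-dibromo-5,7-dihydroxy-2-(2,3-dimethoxyphenyl)-4H-chromen-4-one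
Product: 5 5,7-dihydroxy-6,8-dimethoxy-2-(2,3-dimethoxyphenyl)-4H-chromen-4-one (target)
Conditions: NaOMe (25 wt % in MeOH, 12 equiv), CuBr (30 mol %), DMF, 110 °C, Ar; then 1 M HCl, 0 °C
Reagents that add atoms: sodium methoxide, [Na+].[O-]C
Why: This is a copper-catalysed Ullmann-type methoxylation of aryl bromides ortho to phenoxides (the reaction type that turns 3,5-dibromo-4-hydroxybenzaldehyde into syringaldehyde), in which any base-induced opening and reclosure of ring C (Wessely–Moser type) is degenerate because C6 and C8 carry identical groups at start and end, and acidification returns the free 5,7-diol.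

Compound list
1 | 5,7-dihydroxy-4H-chromen-4-one | O=c1ccoc2cc(O)cc(O)c12 | starting material
2 | (2,3-dimethoxyphenyl)boronic acid | COc1cccc(B(O)O)c1OC | starting material
3 | 5,7-dihydroxy-2-(2,3-dimethoxyphenyl)-4H-chromen-4-one | COc1cccc(-c2cc(=O)c3c(O)cc(O)cc3o2)c1OC | intermediate
4 | 6,8-dibromo-5,7-dihydroxy-2-(2,3-dimethoxyphenyl)-4H-chromen-4-one | COc1cccc(-c2cc(=O)c3c(O)c(Br)c(O)c(Br)c3o2)c1OC | intermediate
5 | 5,7-dihydroxy-6,8,2′,3′-tetramethoxyflavone (achiral) | COc1cccc(-c2cc(=O)c3c(O)c(OC)c(O)c(OC)c3o2)c1OC | target

Total step count: 3. Longest linear sequence: 3.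

Steps most likely to fail

Step 1. Insertion into the electron-rich, chelating chromone may be slow. Protodeboronation, oxidation and homocoupling of the hindered boronic acid could then consume the aryl donor, and the 5-OH/C4=O chelate could capture palladium.
- The fallback reverses the polarity and masks the phenols.
- From 1, double protection (MOMCl, NaH, DMF) should give 5,7-bis(methoxymethoxy)-4H-chromen-4-one F1.
- C2-selective deprotonative zincation with a TMP-zinc amide base (TMPZnCl·LiCl type, THF) should give [5,7-bis(methoxymethoxy)-4-oxo-4H-chromen-2-yl]zinc chloride F2.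
- Negishi coupling with commercial 1-iodo-2,3-dimethoxybenzene (Pd(0), tri(2-furyl)phosphine) should give 2-(2,3-dimethoxyphenyl)-5,7-bis(methoxymethoxy)-4H-chromen-4-one F3.
- HCl in MeOH removes both acetals and the sequence comes back at 3.

Step 3. Hydrodebromination may compete with C–O bond formation, the exchange may stall after the first bromide, and the very electron-rich bis-phenoxide may be oxidised by traces of air.
- The fallback replaces C–O coupling by C–B formation and oxidation on protected material.
- From 4, benzylation (BnBr, K2CO3, DMF) should give 5,7-bis(benzyloxy)-6,8-dibromo-2-(2,3-dimethoxyphenyl)-4H-chromen-4-one F4.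
- Double Miyaura borylation (B2pin2, Pd/SPhos, KOAc, dioxane) should give the 6,8-bis(pinacolboronate) of 5,7-bis(benzyloxy)-2-(2,3-dimethoxyphenyl)-4H-chromen-4-one F5.
- Oxidation (H2O2, aq. NaOH, THF) should give 5,7-bis(benzyloxy)-6,8-dihydroxy-2-(2,3-dimethoxyphenyl)-4H-chromen-4-one F6.
- Methylation (MeI, K2CO3, acetone) should give 5,7-bis(benzyloxy)-6,8-dimethoxy-2-(2,3-dimethoxyphenyl)-4H-chromen-4-one F7.
- Hydrogenolysis (H2, Pd/C, EtOAc) comes back at 5.

Step 2. Site selectivity may be lost, with bromination spilling over to ring B (C5′/C6′) or C3, or over-bromination of ring A to a dienone.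
- The fallback inverts the order of events so that no ring B is present during halogenation.
- From 1, NBS (2 equiv, DMF) should give 6,8-dibromo-5,7-dihydroxy-4H-chromen-4-one F8.
- F8 is then arylated with 2 under the oxidative boron-Heck conditions of step 1 and comes back at 4. Nitrogen-ligated Pd(II)/O2 systems are expected to leave hindered, electron-rich aryl bromides untouched.

Further compounds
F1 | step 1 | 5,7-bis(methoxymethoxy)-4H-chromen-4-one | COCOc1cc(OCOC)c2c(=O)ccoc2c1
F2 | step 1 | [5,7-bis(methoxymethoxy)-4-oxo-4H-chromen-2-yl]zinc chloride | COCOc1cc(OCOC)c2c(=O)cc([Zn]Cl)oc2c1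
F3 | step 1 | 2-(2,3-dimethoxyphenyl)-5,7-bis(methoxymethoxy)-4H-chromen-4-one | COCOc1cc(OCOC)c2c(=O)cc(-c3cccc(OC)c3OC)oc2c1
F4 | step 3 | 5,7-bis(benzyloxy)-6,8-dibromo-2-(2,3-dimethoxyphenyl)-4H-chromen-4-one | COc1cccc(-c2cc(=O)c3c(OCc4ccccc4)c(Br)c(OCc4ccccc4)c(Br)c3o2)c1OC
F5 | step 3 | 6,8-bis(pinacolboronate) of 5,7-bis(benzyloxy)-2-(2,3-dimethoxyphenyl)-4H-chromen-4-one | COc1cccc(-c2cc(=O)c3c(OCc4ccccc4)c(B4OC(C)(C)C(C)(C)O4)c(OCc4ccccc4)c(B4OC(C)(C)C(C)(C)O4)c3o2)c1OC
F6 | step 3 | 5,7-bis(benzyloxy)-6,8-dihydroxy-2-(2,3-dimethoxyphenyl)-4H-chromen-4-one | COc1cccc(-c2cc(=O)c3c(OCc4ccccc4)c(O)c(OCc4ccccc4)c(O)c3o2)c1OC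
F7 | step 3 | 5,7-bis(benzyloxy)-6,8-dimethoxy-2-(2,3-dimethoxyphenyl)-4H-chromen-4-one | COc1cccc(-c2cc(=O)c3c(OCc4ccccc4)c(OC)c(OCc4ccccc4)c(OC)c3o2)c1OC
F8 | step 2 | 6,8-dibromo-5,7-dihydroxy-4H-chromen-4-one | O=c1ccoc2c(Br)c(O)c(Br)c(O)c12
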